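1. Free monomer plus monomer in chains stays at the charge within the scatter: the theta run ends at 101%, the zeta run at 101%. One curve, monomer in chains as a fraction of the charge, therefore describes each run.

| setting | theta | zeta | flask |
|---|---|---|---|
| free monomer | 0.020 M | 0.020 M | 0.020 M |
| pre-initiator | 0.67 mM | 1.5 mM | 1.0 mM |
| remark | run made earlier | run made earlier |  |
| time |  |  | 6.0 d |

| run | time / d | monomer in chains / % | free monomer / % |
|---|---|---|---|
| theta | 0.625 | 7.2 | 90.4 |
| theta | 0.833 | 12.9 | 86.5 |
| theta | 1.25 | 24.4 | 74.3 |
| theta | 2.08 | 44.9 | 53.5 |
| theta | 3.00 | 59.1 | 38.7 |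
| theta | 5.00 | 71.4 | 30.6 |
| theta | 8.00 | 73.3 | 28.1 |
| zeta | 0.417 | 8.2 | 89.5 |
| zeta | 1.04 | 36.6 | 63.4 |
| zeta | 2.08 | 63.3 | 35.2 |
| zeta | 3.00 | 71.0 | 29.1 |
| zeta | 4.00 | 71.8 | 26.5 |
| zeta | 6.00 | 73.0 | 27.6 |
| zeta | 8.00 | 73.3 | 27.5 |

(readings scatter by 1 percentage point)

- average number of monomer units in a chain (chains begun, living or dead) at 6.0 d
- part of the free monomer that has reacted at 6.0 d

- the average divides the monomer in chains by the number of chains begun, living and dead together
- the numbers in the tables scatter with a standard deviation of 1 percentage point
- the earlier runs do not show the number of chains; that part of a forecast is a guess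

2. Start: the theta run climbs at 0.115 /d up to its first reading, then faster, at 0.247 /d, so what carries the reaction is still growing.

3. Crossing, where the fraction reaches one half: the readings give 2.35 d for theta and 1.55 d for zeta. Their ratio, 1.52, matches the root of the inverse charges of pre-initiator, 1.50. That scaling puts the flask's crossing near 1.93 d.

4. Knee: theta has flattened by 5.00 d, which scales to 4.09 d for the flask, earlier than 6.0 d.

5. Level: the runs end at 73.3% and 73.3%, equal within the scatter despite different charges of pre-initiator. The flask should therefore reach their mean, 73.3%.

6. The chain load (theoretical chain length) is that level times the ratio of free monomer charged to pre-initiator charged: 14.7 units for the flask. Dividing it by the share of pre-initiator that begins a chain gives the average. The runs do not show that share, so this reckoning commits to an average of at least the load, if each pre-initiator begins at most one chain.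

The forecast gives 16 and 72.7%, “assuming one chain per activated pre-initiator, which is a guess”.

The flask gives 22.1 and 72.6%.

    pre-initiator → initiator (k = 9.60 × 10⁻⁶ /s)
    initiator → spent initiator (k = 7.40 × 10⁻⁵ /s)
    free monomer + living end → monomer in chains + living end, rate k3*[living end]*[free monomer] (k = 0.0220 /M/s)
    free monomer + initiator → living end + monomer in chains (k = 0.0110 /M/s)
    monomer in chains + living end → free monomer + living end, rate k5*[living end] as long as [monomer in chains] is above zero (k = 1.20 × 10⁻⁴ /s)

Against the flask's load, that average means that a share of about 0.664 of the pre-initiator charged began chains; at 6.00 d the flask holds 6.57 × 10⁻⁴ M of living end beside 3.35 × 10⁻⁴ M of spent initiator. The neighbouring flask, charged with 0.0017 M of pre-initiator, has a load of 8.62, and the same share would give 13.0. In that neighbouring flask 72.7% of the free monomer has reacted and the average is 13.7, a share of about 0.629.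

The runs were computed for an exercise; noise was put on by code.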